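## Retrosynthetic overview

1. Target ⇒ 6‑acetyl‑7‑hydroxy‑2,2‑dimethyl‑2H‑chromene + (Z)‑4‑acetoxy‑2‑methylbut‑2‑enoic acid. One iodine(III)‑induced acyloxylation forms the C3–O ester bond, shifts the pyran oxygen from CMe2 to C3 (six‑ to five‑membered ring contraction, CMe2 becoming the isopropenyl group) and sets both stereocentres.
2. Chromene ⇒ 6‑acetyl‑7‑hydroxy‑2,2‑dimethylchroman (dehydrogenation) ⇒ 2,2‑dimethylchroman‑7‑ol (C6 acetylation) ⇒ resorcinol + 2‑methylbut‑3‑en‑2‑ol.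
3. Acid ⇒ (Z)‑3‑iodobut‑2‑enyl acetate (hydroxycarbonylation) ⇒ (Z)‑3‑iodobut‑2‑en‑1‑ol ⇒ but‑2‑yn‑1‑ol (trans‑hydroalumination/iodination fixes Z).
4. Ring order: the benzene ring is bought, the pyran ring is made first (step 1), and the dihydrofuran ring is made last by contraction of the pyran (step 7).

The target read from the SMILES is the trans‑(2R,3S) diastereomer with a (Z) side chain.

Assumption: the (R,R)‑lactate aryl‑λ3‑iodane is taken to attack the C3 Re face of the chromene, by analogy (from memory, not checked) with the (S)‑benzylic C–O bond this reagent family forms with styrenes; the mirror‑image reagent from the other lactate is used if the first run shows the opposite sense.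

Reagent I* (step 7): {2,6‑bis[(R)‑1‑methoxy‑1‑oxopropan‑2‑yloxy]phenyl}‑λ3‑iodanediyl diacetate, COC(=O)[C@@H](C)Oc1cccc(O[C@H](C)C(=O)OC)c1I(OC(C)=O)OC(C)=O. Ar* below is its aryl group.

## Route

Step 1
Reactants: 1 resorcinol (3 equiv); 2 2‑methylbut‑3‑en‑2‑ol
Product: 4 2,2‑dimethylchroman‑7‑ol, via 4‑prenylresorcinol 3 (not isolated)
Conditions: 85% HCO2H, 100 °C, 3 h
Reagents that add atoms: none
Why: Acid‑catalysed Friedel–Crafts prenylation of resorcinol at C4 followed by Markovnikov hydroalkoxylation of the prenyl group by the ortho OH closes the chroman; excess 1 limits double annulation and no stereocentre is formed.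

Step 2
Reactants: 4 2,2‑dimethylchroman‑7‑ol
Product: 5 1‑(7‑hydroxy‑2,2‑dimethylchroman‑6‑yl)ethan‑1‑one
Conditions: AcOH (1.5 equiv), PPA, 75 °C, 2 h
Reagents that add atoms: acetic acid CC(=O)O
Why: Nencki‑type Friedel–Crafts acetylation goes to C6 (ortho to OH, para to the ring oxygen) because C8 is flanked by two oxygens, and the product is stabilised as the hydrogen‑bonded o‑hydroxyacetophenone.

Step 3
Reactants: 5 1‑(7‑hydroxy‑2,2‑dimethylchroman‑6‑yl)ethan‑1‑one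
Product: 6 1‑(7‑hydroxy‑2,2‑dimethyl‑2H‑chromen‑6‑yl)ethan‑1‑one
Conditions: DDQ (1.2 equiv), 1,4‑dioxane, reflux, 6 h
Reagents that add atoms: none
Why: DDQ dehydrogenation of a chroman: hydride abstraction from benzylic C4 (cation stabilised by the para OH and the ortho ring oxygen) and loss of H‑3 give the 2H‑chromene.

Step 4
Reactants: 7 but‑2‑yn‑1‑ol
Product: 9 (Z)‑3‑iodobut‑2‑en‑1‑ol, via cyclic alkenylalanate 8 (not isolated)
Conditions: Red‑Al (1.6 equiv), THF, 0 °C → rt; then I2, −78 → 0 °C; Rochelle salt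
Reagents that add atoms: iodine II
Why: Alkoxide‑directed trans‑hydroalumination puts hydride on C2 and aluminium on C3 inside a five‑membered oxaaluminacycle, and iodinolysis of the C–Al bond with retention leaves iodine cis to CH2OH (Z).

Step 5
Reactants: 9 (Z)‑3‑iodobut‑2‑en‑1‑ol
Product: 10 (Z)‑3‑iodobut‑2‑en‑1‑yl acetate
Conditions: Ac2O, pyridine, DMAP (cat.), CH2Cl2, 0 °C
Reagents that add atoms: acetic anhydride CC(=O)OC(C)=O
Why: DMAP‑catalysed O‑acetylation of a primary allylic alcohol, which leaves the vinyl iodide and the alkene geometry untouched.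

Step 6
Reactants: 10 (Z)‑3‑iodobut‑2‑en‑1‑yl acetate
Product: 11 (Z)‑4‑acetoxy‑2‑methylbut‑2‑enoic acid
Conditions: PdCl2(PPh3)2 (5 mol %), CO (1 atm), KOAc (2.5 equiv), H2O (10 equiv), DMF, 40 °C; then pH 3
Reagents that add atoms: carbon monoxide [C-]#[O+]; water O
Why: Pd‑catalysed hydroxycarbonylation (oxidative addition to the vinyl C–I bond, CO insertion, hydrolysis of the acylpalladium) proceeds with retention of alkene geometry, and acetate as base makes any acyl exchange at the allylic acetate degenerate.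

Step 7
Reactants: 6 1‑(7‑hydroxy‑2,2‑dimethyl‑2H‑chromen‑6‑yl)ethan‑1‑one; 11 (Z)‑4‑acetoxy‑2‑methylbut‑2‑enoic acid
Product: 14 (2R,3S)‑5‑acetyl‑6‑hydroxy‑2‑(prop‑1‑en‑2‑yl)‑2,3‑dihydro‑1‑benzofuran‑3‑yl (2Z)‑4‑acetoxy‑2‑methylbut‑2‑enoate, via bis(acyloxy)iodane 12 (not isolated), via iodanyl chroman adduct 13 (not isolated)
Conditions: reagent I* (1.2 equiv), 11 (2.6 equiv), PhCl, 40 °C, 20 mbar (AcOH removed); then 6 (1.0 equiv), TfOH (10 mol %), 4 Å MS, CH2Cl2, −78 → −40 °C; cold aq. NaHCO3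
Reagents that add atoms: none
Why: Proposed new method: iodine(III)‑induced acyloxylative ring contraction – ligand exchange gives 12, whose TfOH‑activated iodine adds to the electron‑rich C3=C4 bond of 6 at C3 from the Re face (face selection by the two lactate arms) while a carboxylate enters anti at the cation‑stabilised benzylic C4 to give trans‑diequatorial (3R,4S)‑13; there the C3–I bond is antiperiplanar to the C2–O1 ring bond, so the ring oxygen shifts from C2 to C3 with inversion as the hypernucleofugal Ar*I leaves (aryloxiranium‑like 1,2‑shift) and the freed carboxylate takes a methyl proton to give the isopropenyl group, so anti addition plus invertive shift fixes the trans‑(2R,3S) pair in one operation; Prévost‑type carboxylate participation would need the diaxial conformer and the chelated phenol exchanges only slowly at iodine; closest known reaction types are the enantioselective Prévost–Woodward dioxygenation of styrenes with chiral lactate aryl‑λ3‑iodanes, the iodine(III)‑mediated ring contraction of 1,2‑dihydronaphthalenes and the sulfonate‑ or DAST‑induced ring contraction of 2,2‑dimethylchroman‑3‑ols.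

## Compound list

1 | resorcinol (benzene‑1,3‑diol) | Oc1cccc(O)c1 | starting material
2 | 2‑methylbut‑3‑en‑2‑ol | CC(C)(O)C=C | starting material
3 | 4‑(3‑methylbut‑2‑en‑1‑yl)benzene‑1,3‑diol (4‑prenylresorcinol) | CC(C)=CCc1ccc(O)cc1O | intermediate
4 | 2,2‑dimethylchroman‑7‑ol | CC1(C)CCc2ccc(O)cc2O1 | intermediate
5 | 1‑(7‑hydroxy‑2,2‑dimethylchroman‑6‑yl)ethan‑1‑one | CC(=O)c1cc2CCC(C)(C)Oc2cc1O | intermediate
6 | 1‑(7‑hydroxy‑2,2‑dimethyl‑2H‑chromen‑6‑yl)ethan‑1‑one | CC(=O)c1cc2C=CC(C)(C)Oc2cc1O | intermediate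
7 | but‑2‑yn‑1‑ol | CC#CCO | starting material
8 | sodium 2,2‑bis(2‑methoxyethoxy)‑3‑methyl‑2,5‑dihydro‑1,2‑oxaluminol‑2‑uide (cyclic alkenylalanate, Al cis to CH2O) | CC1=CCO[Al-]1(OCCOC)OCCOC.[Na+] | intermediate
9 | (Z)‑3‑iodobut‑2‑en‑1‑ol | OC/C=C(/C)I | intermediate
10 | (Z)‑3‑iodobut‑2‑en‑1‑yl acetate | CC(=O)OC/C=C(/C)I | intermediate
11 | (Z)‑4‑acetoxy‑2‑methylbut‑2‑enoic acid | CC(=O)OC/C=C(/C)C(=O)O | intermediate
12 | bis[(Z)‑4‑acetoxy‑2‑methylbut‑2‑enoyloxy](Ar*)‑λ3‑iodane, Ar* = 2,6‑bis[(R)‑1‑methoxy‑1‑oxopropan‑2‑yloxy]phenyl | COC(=O)[C@@H](C)Oc1cccc(O[C@H](C)C(=O)OC)c1I(OC(=O)/C(C)=C\COC(C)=O)OC(=O)/C(C)=C\COC(C)=O | intermediate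
13 | (3R,4S)‑6‑acetyl‑7‑hydroxy‑2,2‑dimethyl‑3‑[Ar*{(Z)‑4‑acetoxy‑2‑methylbut‑2‑enoyloxy}‑λ3‑iodanyl]chroman‑4‑yl (Z)‑4‑acetoxy‑2‑methylbut‑2‑enoate (iodine at C3 trans to the C4 ester) | CC(=O)c1cc2[C@H](OC(=O)/C(C)=C\COC(C)=O)[C@@H](I(OC(=O)/C(C)=C\COC(C)=O)c3c(O[C@H](C)C(=O)OC)cccc3O[C@H](C)C(=O)OC)C(C)(C)Oc2cc1O | intermediate
14 | (2R,3S)‑5‑acetyl‑6‑hydroxy‑2‑(prop‑1‑en‑2‑yl)‑2,3‑dihydro‑1‑benzofuran‑3‑yl (2Z)‑4‑acetoxy‑2‑methylbut‑2‑enoate (2,3‑trans) | C=C(C)[C@H]1Oc2cc(O)c(C(C)=O)cc2[C@@H]1OC(=O)/C(C)=C\COC(C)=O | target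

## Step count and risks

Total step count: 7. Longest linear sequence: 4 steps (1 → 4 → 5 → 6 → 14; the acid branch 7 → 9 → 10 → 11 → 14 is equally long).

Three steps most likely to fail:

Step 7 (the proposed new step). Risks are a low or reversed facial preference, capture of the iodane by the neighbouring ester (dioxolanylium, simple dioxygenation), aryl instead of oxygen migration, oxidation of the phenol, and acid‑induced loss of the benzylic ester from the product to give the benzofuran. The fallback uses known chemistry only, sets out from 6 and 11 and comes back at 14. Jacobsen–Katsuki epoxidation of 6 with (R,R)‑Mn(salen)Cl, NMO and mCPBA in CH2Cl2 at −78 °C gives (3R,4R)‑6‑acetyl‑3,4‑epoxy‑7‑hydroxy‑2,2‑dimethylchroman F1. Opening of the epoxide by 11 (1.5 equiv, CH2Cl2, 0 °C → rt) at the benzylic carbon with inversion gives the trans hydroxy ester (3R,4S)‑6‑acetyl‑3,7‑dihydroxy‑2,2‑dimethylchroman‑4‑yl (Z)‑4‑acetoxy‑2‑methylbut‑2‑enoate F2. Treatment with Tf2O (1.05 equiv) and 2,6‑di‑tert‑butyl‑4‑methylpyridine in CH2Cl2 at −78 → −20 °C forms the C3 triflate (3R,4S)‑6‑acetyl‑7‑hydroxy‑2,2‑dimethyl‑3‑(triflyloxy)chroman‑4‑yl (Z)‑4‑acetoxy‑2‑methylbut‑2‑enoate F3, not isolated, which undergoes the known dehydrative ring contraction of 2,2‑dimethylchroman‑3‑ols (O1 shift with inversion at C3, loss of a methyl proton) to 14.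

Step 6. The risk is that Pd(0) ionises the allylic acetate of 10 or 11 and the carboxylate closes to 3‑methylfuran‑2(5H)‑one. The fallback avoids palladium, sets out from 9 and comes back at 11. Silylation (TBSCl, imidazole, DMF) gives (Z)‑tert‑butyl[(3‑iodobut‑2‑en‑1‑yl)oxy]dimethylsilane F4. Iodine–lithium exchange (t‑BuLi, 2.1 equiv, Et2O, −78 °C) gives with retention (E)‑[4‑(tert‑butyldimethylsilyloxy)but‑2‑en‑2‑yl]lithium F5, which is trapped with Boc2O as tert‑butyl (Z)‑4‑(tert‑butyldimethylsilyloxy)‑2‑methylbut‑2‑enoate F6. HF·pyridine in THF at 0 °C frees tert‑butyl (Z)‑4‑hydroxy‑2‑methylbut‑2‑enoate F7, whose bulky ester resists lactonisation, and Ac2O/pyridine added to the same flask gives tert‑butyl (Z)‑4‑acetoxy‑2‑methylbut‑2‑enoate F8. TFA in CH2Cl2 at 0 °C then gives 11.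

Step 1. The risks are the 5‑hydroxy regioisomer, double annulation and uncyclised prenylresorcinols. The fallback replaces alkylation by acylative annulation, sets out from 1 and comes back at 4. Resorcinol and 3‑methylbut‑2‑enoic acid (CC(C)=CC(=O)O, bought) in MeSO3H/P2O5 at 70 °C give, by regioselective Friedel–Crafts acylation and oxa‑Michael closure, 7‑hydroxy‑2,2‑dimethylchroman‑4‑one F9. Clemmensen reduction (Zn(Hg), HCl, EtOH/toluene, reflux) of the aryl ketone then gives 4.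

## Further compounds

F1 | step 7 | (3R,4R)‑6‑acetyl‑3,4‑epoxy‑7‑hydroxy‑2,2‑dimethylchroman | CC(=O)c1cc2[C@H]3O[C@H]3C(C)(C)Oc2cc1O
F2 | step 7 | (3R,4S)‑6‑acetyl‑3,7‑dihydroxy‑2,2‑dimethylchroman‑4‑yl (Z)‑4‑acetoxy‑2‑methylbut‑2‑enoate | CC(=O)c1cc2[C@H](OC(=O)/C(C)=C\COC(C)=O)[C@@H](O)C(C)(C)Oc2cc1O
F3 | step 7 | (3R,4S)‑6‑acetyl‑7‑hydroxy‑2,2‑dimethyl‑3‑(triflyloxy)chroman‑4‑yl (Z)‑4‑acetoxy‑2‑methylbut‑2‑enoate | CC(=O)c1cc2[C@H](OC(=O)/C(C)=C\COC(C)=O)[C@@H](OS(=O)(=O)C(F)(F)F)C(C)(C)Oc2cc1O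
F4 | step 6 | (Z)‑tert‑butyl[(3‑iodobut‑2‑en‑1‑yl)oxy]dimethylsilane | CC(C)(C)[Si](C)(C)OC/C=C(/C)I
F5 | step 6 | (E)‑[4‑(tert‑butyldimethylsilyloxy)but‑2‑en‑2‑yl]lithium | CC(C)(C)[Si](C)(C)OC/C=C(/C)[Li]
F6 | step 6 | tert‑butyl (Z)‑4‑(tert‑butyldimethylsilyloxy)‑2‑methylbut‑2‑enoate | CC(C)(C)[Si](C)(C)OC/C=C(/C)C(=O)OC(C)(C)C
F7 | step 6 | tert‑butyl (Z)‑4‑hydroxy‑2‑methylbut‑2‑enoate | OC/C=C(/C)C(=O)OC(C)(C)C
F8 | step 6 | tert‑butyl (Z)‑4‑acetoxy‑2‑methylbut‑2‑enoate | CC(=O)OC/C=C(/C)C(=O)OC(C)(C)C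
F9 | step 1 | 7‑hydroxy‑2,2‑dimethylchroman‑4‑one | CC1(C)CC(=O)c2ccc(O)cc2O1
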